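## Analysis of the target

The target is a flavanonol, a 2-aryl-3-hydroxychroman-4-one, numbered here O1, C2, C3, C4, C4a, C5 to C8 and C8a, with ring B primed and the chain counted from the benzylic carbon C1''. Ring A carries a methoxy group at C5, a free hydroxyl at C7 and, at C8, a (2R)-5-hydroxy-5-methyl-2-(prop-1-en-2-yl)hexyl chain, so C6 is its only unsubstituted position; ring B is a 2,4-dihydroxyphenyl group on C2. There are three stereocentres: C2 (R) and C3 (R) are adjacent and trans on ring C, while C2'' (R) in the chain is isolated from them by the arene and can neither control them nor be controlled by them. The sensitive groups are the benzylic C2–O1 bond, which ionises easily because the ortho and para oxygens of ring B stabilise a cation at C2; the β-aryloxy ketone, which opens by retro-oxa-Michael reaction in base; and the isopropenyl group and tertiary alcohol, which react with acid and with the neighbouring C7 phenol. The synthesis is hard because a fully differentiated, pentasubstituted ring A must be joined regioselectively to the chain and to ring C, because the trans C2/C3 pattern must be fixed in absolute terms without C2 ever becoming a reacting centre, and because the chain stereocentre needs its own source of chirality. The strategy rests on one feature: the O1–C8a bond lies ortho to the C4 carbonyl on C4a, so a fluorine on C8a is activated for nucleophilic aromatic substitution by the C2 oxygen, and ring C can be closed at the aryl carbon instead of at C2.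

## Retrosynthetic reasoning

**34 from 33 (O–protecting groups).** The last operation only unmasks hydroxyl groups. All four acetal ethers and the silyl ether of 33 are chosen to fall to one mild acid treatment, so no redox or C–C chemistry has to be done on the finished flavanonol. The forward step must cleave the deactivated C3 acetal without protonating the isopropenyl group.

**33 from 31 (O1–C8a).** Ring C is opened at the aryl–oxygen bond, not at C2–O1. Cutting C2–O1 would require a substitution at the doubly activated benzylic carbon, which would ionise and lose its configuration. Cutting O1–C8a leaves C2 as a spectator and turns the ring oxygen into the secondary alkoxide of an open-chain β-hydroxy ketone, 31, with fluorine as the leaving group ortho to the ketone. The forward reaction must make this six-ring O-arylation faster than retro-aldol cleavage, enolisation at C3 and closure through the C3 oxygen.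

**31 from 18 and 28 (C4–C4a).** The ketone is cut between the carbonyl carbon and ring A, giving an aryl anion on 18 and the N-methoxy-N-methylamide 28. The cut is made here, and not at C2–C3 of an aryl ketone, because no dependable reagent-controlled anti-aldol exists for an α-alkoxymethyl aryl ketone, whereas both stereocentres can be set with an auxiliary on an imide before ring A is attached. The price is one more step in the whole synthesis; the gain is a shorter longest linear sequence and a stereochemically defined precursor. The forward step needs metalation of 18 only at the C–H flanked by fluorine and methoxy, and mono-addition to the amide.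

**28 from 25 and 20 (C2–C3).** The two adjacent stereocentres are disconnected together by an anti-aldol between the glycolyl imide 25 and the aldehyde 20, by way of the adduct 27. This bond is the only one whose formation creates both centres at once and leaves the α-oxygen already protected and the β-oxygen free, exactly as the ring closure requires. The forward reaction needs the anti relationship and the (2R,3R) absolute sense.

**25 and 20 from 23, 1, 21 and 19.** Imide 25 comes from acid 23 (from methyl glycolate 21 through 22) and the oxazolidinone 1; aldehyde 20 comes from 19 by acetal protection. These are functional-group operations with no selectivity issue.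

**18 from 15 and 11 (C8–C1'').** The benzylic bond is cut to an aryl iodide 15 and a primary alkylzinc reagent 17, made from iodide 11. The stereocentre is β to the metal and is not involved, so it cannot be scrambled. A polar alkylation of an aryllithium by the β-branched iodide would be slow and would compete with loss of lithium fluoride.

**15 from 13 and 12 (C8–I).** The iodine is introduced by directed metalation of the acetal ether 13 of phenol 12. The carbon between fluorine and the chelating acetal ether is the target position; an amide base is chosen so that only protons next to fluorine are removed.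

**11 from 4 and 5 (C2''–C3'').** The chain is cut next to its stereocentre into the dienolate of imide 4 and prenyl bromide 5. Deconjugative α-alkylation sets the stereocentre and creates the isopropenyl group in one operation; the carbonyl carbon becomes C1''. A cyclic monoterpene from the chiral pool would also supply such a stereocentre, but ring cleavage leaves one carbon too many between it and the arene, and removing that carbon would pass through a racemisation-prone α-branched β,γ-unsaturated aldehyde. The tertiary alcohol is made by epoxidation and hydride opening at the imide stage (7 to 8 to 9), where no free hydroxyl can attack the epoxide. Imide 4 comes from 1 and acid chloride 2; the same auxiliary serves both fragments.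

## Alternatives that were turned down

**Alternative 1:** Ring A itself is disconnected (C7–C8, C4a–C8a and C6–C7) by a Danheiser benzannulation. In the forward sense the siloxyalkyne A2, which already carries the protected chain, is heated with 3-methoxycyclobut-2-en-1-one A3; electrocyclic opening to a vinylketene, cycloaddition with the alkyne, a second opening and a six-electron closure give the resorcinol monosilyl ether A1. In its favour, the substitution pattern of ring A is fixed by construction, with no reliance on the regioselectivity of a directed metalation; on this point it is stronger than the chosen route, whose step 8 carries a real regiochemical risk. Against it, A1 contains neither the C4 carbon nor a leaving group at C8a. Ring C and both stereocentres remain to be built, and because O1 is already a phenol oxygen the closure would have to take place at C2, the carbon that ionises. A2 also needs several steps from a chain ester, and the annulation requires prolonged heating. The chosen route buys ring A ready-made and spends its steps on the stereocentres and on a closure that leaves C2 untouched.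

**Alternative 2:** The C2–C3 bond is disconnected through a one-carbon ring expansion. The forward key step treats the α-hydroxy aldehyde A5, a 2-aryl-3-hydroxy-2,3-dihydrobenzofuran-3-carbaldehyde, with a mild Lewis acid such as Sc(OSO2CF3)3. C2 shifts from the carbinol carbon to the formyl carbon, the five-membered ring becomes ring C, and the silyl-protected flavanonol A4 results. In its favour, this is an atom-economical isomerisation that delivers the free C3 hydroxyl directly and needs no leaving group on ring A. Against it, a Lewis acid is applied to a substrate whose C2–O1 bond is benzylic and activated by two silyloxy groups, so ring opening at C2 competes with the shift. Migration of the aryl carbon C3a instead of C2 would give the isomeric 4-hydroxychroman-3-one. The configuration at C3 depends on a stereodefined quaternary carbinol in A5, which is harder to make than the two secondary centres of 31. Aryl silyl ethers would also have to survive the route. The chosen strategy sets both centres in one auxiliary-controlled aldol and closes the ring under basic conditions that do not touch C2.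

**Alternative 3:** The C3–C4 bond is disconnected by an intramolecular crossed benzoin reaction. In the forward sense a chiral triazolylidene carbene adds to the ring-A formyl group of dialdehyde A7; the resulting Breslow intermediate attacks the aliphatic formyl group, and the acetal-protected flavanonol A6 is formed while the labile α-aryloxy aldehyde centre equilibrates. In its favour, the step is catalytic, sets C2 and C3 during ring closure without an auxiliary, and tolerates the free tertiary alcohol; in step count for the stereocentres it is stronger than the chosen route, which spends six steps on the ring-B fragment. Against it, A7 must be made by O-alkylation of a hindered phenol at the very benzylic carbon that ionises. A7 can also lose the phenoxide by β-elimination under the basic carbene conditions. The more accessible aliphatic aldehyde, not the di-ortho-substituted aryl aldehyde, is the likelier site of carbene addition, which would give the 3-oxo-4-hydroxy isomer. Trans selectivity in such a dynamic closure has no close model. The chosen route is longer but each stereocentre is set by a reaction whose sense can be predicted.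

Key step: step 17

## Route

Step 1
Reactants: 1 (4S)-4-benzyl-1,3-oxazolidin-2-one; 2 3-methylbut-2-enoyl chloride
Product: 4 (4S)-4-benzyl-3-(3-methylbut-2-enoyl)-1,3-oxazolidin-2-one, via lithium oxazolidinide 3 (not isolated)
Conditions: n-BuLi, THF, −78 °C; then 2, −78 → 0 °C
Reagents that add atoms: none
Why: N-acylation of the lithiated oxazolidinone by an acid chloride; it attaches the auxiliary that controls the chain stereocentre in step 2.

Step 2
Reactants: 4 (4S)-4-benzyl-3-(3-methylbut-2-enoyl)-1,3-oxazolidin-2-one; 5 1-bromo-3-methylbut-2-ene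
Product: 7 (4S)-4-benzyl-3-[(2S)-5-methyl-2-(prop-1-en-2-yl)hex-4-enoyl]-1,3-oxazolidin-2-one, via sodium Z-dienolate 6 (not isolated)
Conditions: NaN(SiMe3)2, THF, −78 °C; then 5, −78 → −45 °C; AcOH quench
Reagents that add atoms: none
Why: Deconjugative α-alkylation of an N-enoyl oxazolidinone: γ-deprotonation gives the chelated Z-dienolate 6, which is alkylated at the α-carbon by the allylic bromide on the face opposite the benzyl group. This sets the chain stereocentre (2S here, R in the target after the change of priorities) and moves the double bond into the isopropenyl position.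

Step 3
Reactants: 7 (4S)-4-benzyl-3-[(2S)-5-methyl-2-(prop-1-en-2-yl)hex-4-enoyl]-1,3-oxazolidin-2-one
Product: 8 (4S)-4-benzyl-3-[(2S)-2-[(3,3-dimethyloxiran-2-yl)methyl]-3-methylbut-3-enoyl]-1,3-oxazolidin-2-one (both epimers at the oxirane carbon)
Conditions: 3-chloroperoxybenzoic acid (1.05 equiv), NaHCO3, CH2Cl2, −20 → 0 °C
Reagents that add atoms: 3-chloroperoxybenzoic acid, OOC(=O)c1cccc(Cl)c1
Why: Peracid epoxidation favours the electron-rich trisubstituted alkene over the 1,1-disubstituted alkene next to the electron-poor imide carbon. The new oxirane centre is unselective but becomes a CH2 group in step 4, and at the imide stage no hydroxyl is present to open the epoxide.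

Step 4
Reactants: 8 (4S)-4-benzyl-3-[(2S)-2-[(3,3-dimethyloxiran-2-yl)methyl]-3-methylbut-3-enoyl]-1,3-oxazolidin-2-one
Product: 9 (2S)-5-methyl-2-(prop-1-en-2-yl)hexane-1,5-diol
Conditions: LiAlH4, THF, 0 → 40 °C; aqueous potassium sodium tartrate work-up
Reagents that add atoms: none
Why: LiAlH4 cleaves the imide reductively to the primary alcohol and opens the trisubstituted epoxide by hydride attack at its less substituted carbon, which gives the tertiary alcohol. The stereocentre is not enolised by hydride, and the auxiliary 1 is released for reuse in step 13.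

Step 5
Reactants: 9 (2S)-5-methyl-2-(prop-1-en-2-yl)hexane-1,5-diol
Product: 10 (5S)-6-iodo-2-methyl-5-(prop-1-en-2-yl)hexan-2-ol
Conditions: I2, PPh3, imidazole, CH2Cl2, 0 °C
Reagents that add atoms: iodine, II
Why: Appel-type iodination; only the primary hydroxyl forms a reactive alkoxyphosphonium ion, the tertiary one being too hindered.

Step 6
Reactants: 10 (5S)-6-iodo-2-methyl-5-(prop-1-en-2-yl)hexan-2-ol
Product: 11 triethyl{[(5S)-6-iodo-2-methyl-5-(prop-1-en-2-yl)hexan-2-yl]oxy}silane
Conditions: Et3SiOSO2CF3, 2,6-lutidine, CH2Cl2, −78 → 0 °C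
Reagents that add atoms: triethylsilyl trifluoromethanesulfonate, CC[Si](CC)(CC)OS(=O)(=O)C(F)(F)F
Why: Silylation of a tertiary alcohol with a silyl triflate and a hindered pyridine base; the silyl ether masks the only acidic proton of the chain for the organometallic steps and falls under the final acid treatment.

Step 7
Reactants: 12 3-fluoro-5-methoxyphenol
Product: 13 1-fluoro-3-methoxy-5-(methoxymethoxy)benzene
Conditions: MeOCH2Cl, iPr2NEt, CH2Cl2, 0 °C → rt
Reagents that add atoms: chloromethyl methyl ether, COCCl
Why: O-alkylation of the phenol to its methoxymethyl (MOM) ether, which protects the future C7 hydroxyl and serves as the chelating director for step 8.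

Step 8
Reactants: 13 1-fluoro-3-methoxy-5-(methoxymethoxy)benzene
Product: 15 1-fluoro-2-iodo-5-methoxy-3-(methoxymethoxy)benzene, via aryllithium 14 (not isolated)
Conditions: LiTMP (lithium 2,2,6,6-tetramethylpiperidide, from the amine and n-BuLi), THF, −78 °C; then I2, THF, −78 °C → rt
Reagents that add atoms: iodine, II
Why: Directed ortho-metalation followed by iodination. An amide base removes only a proton next to fluorine, so the position between the two ether oxygens is left alone. Of the two fluorine-flanked protons, the one next to the MOM ether should be favoured because its second oxygen chelates lithium in the transition state and in aryllithium 14.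

Step 9
Reactants: 11 triethyl{[(5S)-6-iodo-2-methyl-5-(prop-1-en-2-yl)hexan-2-yl]oxy}silane; 15 1-fluoro-2-iodo-5-methoxy-3-(methoxymethoxy)benzene
Product: 18 triethyl{[(5R)-6-[2-fluoro-4-methoxy-6-(methoxymethoxy)phenyl]-2-methyl-5-(prop-1-en-2-yl)hexan-2-yl]oxy}silane, via alkyllithium 16 (not isolated), via alkylzinc chloride 17 (not isolated)
Conditions: 11, t-BuLi (2.1 equiv), Et2O, −78 °C; ZnCl2, THF, −78 °C → rt; then 15, Pd(OAc)2 (cat.), SPhos (2-dicyclohexylphosphino-2',6'-dimethoxybiphenyl), THF, 45 °C
Reagents that add atoms: none
Why: Negishi coupling: iodine–lithium exchange and transmetalation give the primary alkylzinc 17, which couples with the aryl iodide under zerovalent palladium formed in situ from Pd(OAc)2. The bulky biaryl phosphine speeds reductive elimination over β-hydride elimination. The stereocentre is β to the metal and takes no part.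

Step 10
Reactants: 19 2,4-dihydroxybenzaldehyde
Product: 20 2,4-bis(methoxymethoxy)benzaldehyde
Conditions: NaH, MeOCH2Cl, DMF, 0 °C → rt
Reagents that add atoms: chloromethyl methyl ether, COCCl
Why: Double O-alkylation of the phenoxides; the strong base is used because the C2 hydroxyl is hydrogen-bonded to the aldehyde.

Step 11
Reactants: 21 methyl hydroxyacetate
Product: 22 methyl (methoxymethoxy)acetate
Conditions: MeOCH2Cl, iPr2NEt, CH2Cl2, 0 °C → rt
Reagents that add atoms: chloromethyl methyl ether, COCCl
Why: Acetal protection of the primary alcohol; this oxygen becomes the C3 oxygen, and its MOM ether cannot migrate or act as a nucleophile in the key step.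

Step 12
Reactants: 22 methyl (methoxymethoxy)acetate
Product: 23 (methoxymethoxy)acetic acid
Conditions: LiOH, THF/H2O, 0 °C → rt; then 1 M HCl to pH 3, 0 °C
Reagents that add atoms: lithium hydroxide, [Li+].[OH-]
Why: Ester saponification; the acetal is stable to base and to the brief, cold acidification.

Step 13
Reactants: 23 (methoxymethoxy)acetic acid; 1 (4S)-4-benzyl-1,3-oxazolidin-2-one
Product: 25 (4S)-4-benzyl-3-[(methoxymethoxy)acetyl]-1,3-oxazolidin-2-one, via mixed pivalic anhydride 24 (not isolated)
Conditions: Me3CCOCl, Et3N, THF, −20 °C; then 1, LiCl, −20 °C → rt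
Reagents that add atoms: none
Why: N-acylation of the oxazolidinone through a mixed pivalic anhydride; attack occurs at the less hindered glycolyl carbonyl.

Step 14
Reactants: 25 (4S)-4-benzyl-3-[(methoxymethoxy)acetyl]-1,3-oxazolidin-2-one; 20 2,4-bis(methoxymethoxy)benzaldehyde
Product: 27 (4S)-4-benzyl-3-[(2R,3R)-3-[2,4-bis(methoxymethoxy)phenyl]-3-hydroxy-2-(methoxymethoxy)propanoyl]-1,3-oxazolidin-2-one, via trimethylsilyl ether 26 (not isolated)
Conditions: MgCl2 (20 mol %), Et3N, Me3SiCl, EtOAc, rt; then AcOH/THF/H2O, 0 °C
Reagents that add atoms: none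
Why: Magnesium-halide-catalysed anti-aldol of an N-acyloxazolidinone with an aromatic aldehyde: soft enolisation gives the magnesium-chelated Z-enolate, which adds to the aldehyde through a boat-like transition state on the face away from the benzyl group. Trapping by Me3SiCl as 26 prevents reversal. The enolate face sets the α-carbon (R, the future C3) and the transition-state geometry sets the carbinol carbon anti to it (R, the future C2); dilute acetic acid then removes the silyl group without ionising the benzylic alcohol.

Step 15
Reactants: 27 (4S)-4-benzyl-3-[(2R,3R)-3-[2,4-bis(methoxymethoxy)phenyl]-3-hydroxy-2-(methoxymethoxy)propanoyl]-1,3-oxazolidin-2-one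
Product: 28 (2R,3R)-3-[2,4-bis(methoxymethoxy)phenyl]-3-hydroxy-N-methoxy-2-(methoxymethoxy)-N-methylpropanamide
Conditions: MeNH(OMe)·HCl, AlMe3, CH2Cl2, −20 → 0 °C; aqueous potassium sodium tartrate work-up
Reagents that add atoms: N,O-dimethylhydroxylamine hydrochloride, CNOC.Cl
Why: Aluminium amide transamination of a β-hydroxy imide to the Weinreb amide; the aluminium alkoxide of the free hydroxyl delivers the amide to the exocyclic carbonyl, so neither stereocentre is enolised. The auxiliary is released.

Step 16
Reactants: 18 triethyl{[(5R)-6-[2-fluoro-4-methoxy-6-(methoxymethoxy)phenyl]-2-methyl-5-(prop-1-en-2-yl)hexan-2-yl]oxy}silane; 28 (2R,3R)-3-[2,4-bis(methoxymethoxy)phenyl]-3-hydroxy-N-methoxy-2-(methoxymethoxy)-N-methylpropanamide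
Product: 31 (2R,3R)-3-[2,4-bis(methoxymethoxy)phenyl]-1-{2-fluoro-6-methoxy-4-(methoxymethoxy)-3-[(2R)-5-methyl-2-(prop-1-en-2-yl)-5-(triethylsilyloxy)hexyl]phenyl}-3-hydroxy-2-(methoxymethoxy)propan-1-one, via aryllithium 29 (not isolated), via lithium alkoxide 30 (not isolated)
Conditions: 18, LiTMP (1.0 equiv, from the amine and n-BuLi), THF, −78 °C; then 30 (from 28 and LiN(SiMe3)2, THF, −78 °C), −78 → −40 °C; AcOH, −78 °C
Reagents that add atoms: none
Why: Ortho-metalation and Weinreb ketone synthesis: the amide base removes the only proton of 18 that lies next to fluorine, and aryllithium 29 is kept cold so that it does not lose lithium fluoride. The hydroxyl of 28 is masked as its lithium alkoxide 30, and the chelated tetrahedral adduct releases the ketone only on the cold acidic quench, so neither over-addition nor retro-aldol cleavage should occur.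

Step 17
Reactants: 31 (2R,3R)-3-[2,4-bis(methoxymethoxy)phenyl]-1-{2-fluoro-6-methoxy-4-(methoxymethoxy)-3-[(2R)-5-methyl-2-(prop-1-en-2-yl)-5-(triethylsilyloxy)hexyl]phenyl}-3-hydroxy-2-(methoxymethoxy)propan-1-one
Product: 33 (2R,3R)-2-[2,4-bis(methoxymethoxy)phenyl]-5-methoxy-3,7-bis(methoxymethoxy)-8-[(2R)-5-methyl-2-(prop-1-en-2-yl)-5-(triethylsilyloxy)hexyl]-2,3-dihydro-4H-chromen-4-one, via potassium alkoxide 32 (not isolated)
Conditions: KN(SiMe3)2 (1.0 equiv), THF, −78 → 0 °C; pH 7 buffer
Reagents that add atoms: none
Why: KN(SiMe3)2 converts the C2 hydroxyl of 31 into potassium alkoxide 32, whose oxygen adds to C8a, the fluorine-bearing carbon ortho to the C4 carbonyl, giving a Meisenheimer complex with the charge delocalised into the carbonyl group; loss of fluoride restores the arene and forms O1–C8a. The closest known reaction type is the intramolecular SNAr of alkoxides on ortho-fluoroaryl ketones, used to make chroman-4-ones and related benzo-fused ethers from β-hydroxy ketones. Ring C closes by a 6-exo-trig addition (the attacked C8a=C8 bond lies outside the new ring) followed by elimination. No stereocentre is created: C2 and C3 come from step 14 and neither the C2–O nor the C3–O bond is broken, so the anti relationship of 31 becomes the trans relationship of 33 with retention at both centres. The step needs six-ring O-arylation to outrun retro-aldol cleavage of the β-alkoxy ketone, enolisation at C3 and five-ring closure through the C3 oxygen. The substrate secures this by the MOM ether that blocks the C3 oxygen and cannot migrate, by the small carbonyl-activated fluoride leaving group, by both ring-A alkoxy groups being meta to C8a so that they do not donate to it, and by one equivalent of base at low temperature, which leaves no free base to enolise 31 or 33.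

Step 18
Reactants: 33 (2R,3R)-2-[2,4-bis(methoxymethoxy)phenyl]-5-methoxy-3,7-bis(methoxymethoxy)-8-[(2R)-5-methyl-2-(prop-1-en-2-yl)-5-(triethylsilyloxy)hexyl]-2,3-dihydro-4H-chromen-4-one
Product: 34 (2R,3R)-2-(2,4-dihydroxyphenyl)-3,7-dihydroxy-8-[(2R)-5-hydroxy-5-methyl-2-(prop-1-en-2-yl)hexyl]-5-methoxy-2,3-dihydro-4H-chromen-4-one
Conditions: HCl (1.25 M in MeOH), THF, 0 → 35 °C
Reagents that add atoms: none
Why: Acid-catalysed acetal exchange with methanol removes the four MOM groups and methanolysis removes the triethylsilyl group; cleavage is at O–CH2 and O–Si, so no bond to a stereocentre is broken. The trans arrangement at C2/C3 is also the thermodynamically preferred one, which protects it against any reversible opening at C2.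

## Compound list

1 | (4S)-4-benzyl-1,3-oxazolidin-2-one | O=C1N[C@@H](Cc2ccccc2)CO1 | starting material
2 | 3-methylbut-2-enoyl chloride | CC(C)=CC(Cl)=O | starting material
3 | lithium (4S)-4-benzyl-2-oxo-1,3-oxazolidin-3-ide | [Li]N1[C@@H](Cc2ccccc2)COC1=O | intermediate (not isolated)
4 | (4S)-4-benzyl-3-(3-methylbut-2-enoyl)-1,3-oxazolidin-2-one | CC(C)=CC(=O)N1[C@@H](Cc2ccccc2)COC1=O | intermediate
5 | 1-bromo-3-methylbut-2-ene | CC(C)=CCBr | starting material
6 | sodium (1Z)-1-[(4S)-4-benzyl-2-oxo-1,3-oxazolidin-3-yl]-3-methylbuta-1,3-dien-1-olate | C=C(C)/C=C(\O[Na])N1[C@@H](Cc2ccccc2)COC1=O | intermediate (not isolated)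
7 | (4S)-4-benzyl-3-[(2S)-5-methyl-2-(prop-1-en-2-yl)hex-4-enoyl]-1,3-oxazolidin-2-one | C=C(C)[C@H](CC=C(C)C)C(=O)N1[C@@H](Cc2ccccc2)COC1=O | intermediate
8 | (4S)-4-benzyl-3-[(2S)-2-[(3,3-dimethyloxiran-2-yl)methyl]-3-methylbut-3-enoyl]-1,3-oxazolidin-2-one, both epimers at the oxirane carbon | C=C(C)[C@H](CC2OC2(C)C)C(=O)N1[C@@H](Cc3ccccc3)COC1=O | intermediate
9 | (2S)-5-methyl-2-(prop-1-en-2-yl)hexane-1,5-diol | C=C(C)[C@H](CCC(C)(C)O)CO | intermediate
10 | (5S)-6-iodo-2-methyl-5-(prop-1-en-2-yl)hexan-2-ol | C=C(C)[C@H](CCC(C)(C)O)CI | intermediate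
11 | triethyl{[(5S)-6-iodo-2-methyl-5-(prop-1-en-2-yl)hexan-2-yl]oxy}silane | C=C(C)[C@H](CCC(C)(C)O[Si](CC)(CC)CC)CI | intermediate
12 | 3-fluoro-5-methoxyphenol | COc1cc(O)cc(F)c1 | starting material
13 | 1-fluoro-3-methoxy-5-(methoxymethoxy)benzene | COCOc1cc(OC)cc(F)c1 | intermediate
14 | [2-fluoro-4-methoxy-6-(methoxymethoxy)phenyl]lithium | COCOc1cc(OC)cc(F)c1[Li] | intermediate (not isolated)
15 | 1-fluoro-2-iodo-5-methoxy-3-(methoxymethoxy)benzene | COCOc1cc(OC)cc(F)c1I | intermediate
16 | [(2S)-5-methyl-2-(prop-1-en-2-yl)-5-(triethylsilyloxy)hexyl]lithium | C=C(C)[C@H](CCC(C)(C)O[Si](CC)(CC)CC)C[Li] | intermediate (not isolated)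
17 | chloro[(2S)-5-methyl-2-(prop-1-en-2-yl)-5-(triethylsilyloxy)hexyl]zinc | C=C(C)[C@H](CCC(C)(C)O[Si](CC)(CC)CC)C[Zn]Cl | intermediate (not isolated)
18 | triethyl{[(5R)-6-[2-fluoro-4-methoxy-6-(methoxymethoxy)phenyl]-2-methyl-5-(prop-1-en-2-yl)hexan-2-yl]oxy}silane | C=C(C)[C@H](CCC(C)(C)O[Si](CC)(CC)CC)Cc1c(OCOC)cc(OC)cc1F | intermediate
19 | 2,4-dihydroxybenzaldehyde | O=Cc1ccc(O)cc1O | starting material
20 | 2,4-bis(methoxymethoxy)benzaldehyde | O=Cc1ccc(OCOC)cc1OCOC | intermediate
21 | methyl hydroxyacetate | COC(=O)CO | starting material
22 | methyl (methoxymethoxy)acetate | COCOCC(=O)OC | intermediate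
23 | (methoxymethoxy)acetic acid | COCOCC(=O)O | intermediate
24 | (methoxymethoxy)acetic 2,2-dimethylpropanoic anhydride | COCOCC(=O)OC(=O)C(C)(C)C | intermediate (not isolated)
25 | (4S)-4-benzyl-3-[(methoxymethoxy)acetyl]-1,3-oxazolidin-2-one | COCOCC(=O)N1[C@@H](Cc2ccccc2)COC1=O | intermediate
26 | (4S)-4-benzyl-3-[(2R,3R)-3-[2,4-bis(methoxymethoxy)phenyl]-2-(methoxymethoxy)-3-(trimethylsilyloxy)propanoyl]-1,3-oxazolidin-2-one | O=C(N1[C@@H](Cc2ccccc2)COC1=O)[C@H](OCOC)[C@H](O[Si](C)(C)C)c1ccc(OCOC)cc1OCOC | intermediate (not isolated)
27 | (4S)-4-benzyl-3-[(2R,3R)-3-[2,4-bis(methoxymethoxy)phenyl]-3-hydroxy-2-(methoxymethoxy)propanoyl]-1,3-oxazolidin-2-one | O=C(N1[C@@H](Cc2ccccc2)COC1=O)[C@H](OCOC)[C@H](O)c1ccc(OCOC)cc1OCOC | intermediate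
28 | (2R,3R)-3-[2,4-bis(methoxymethoxy)phenyl]-3-hydroxy-N-methoxy-2-(methoxymethoxy)-N-methylpropanamide | CON(C)C(=O)[C@H](OCOC)[C@H](O)c1ccc(OCOC)cc1OCOC | intermediate
29 | {2-fluoro-6-methoxy-4-(methoxymethoxy)-3-[(2R)-5-methyl-2-(prop-1-en-2-yl)-5-(triethylsilyloxy)hexyl]phenyl}lithium | C=C(C)[C@H](CCC(C)(C)O[Si](CC)(CC)CC)Cc1c(OCOC)cc(OC)c([Li])c1F | intermediate (not isolated)
30 | lithium (1R,2R)-1-[2,4-bis(methoxymethoxy)phenyl]-3-[methoxy(methyl)amino]-2-(methoxymethoxy)-3-oxopropan-1-olate | CON(C)C(=O)[C@H](OCOC)[C@H](O[Li])c1ccc(OCOC)cc1OCOC | intermediate (not isolated)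
31 | (2R,3R)-3-[2,4-bis(methoxymethoxy)phenyl]-1-{2-fluoro-6-methoxy-4-(methoxymethoxy)-3-[(2R)-5-methyl-2-(prop-1-en-2-yl)-5-(triethylsilyloxy)hexyl]phenyl}-3-hydroxy-2-(methoxymethoxy)propan-1-one | C=C(C)[C@H](CCC(C)(C)O[Si](CC)(CC)CC)Cc1c(OCOC)cc(OC)c(C(=O)[C@H](OCOC)[C@H](O)c2ccc(OCOC)cc2OCOC)c1F | intermediate
32 | potassium alkoxide of 31 at the C3 carbinol oxygen of the propanone chain | C=C(C)[C@H](CCC(C)(C)O[Si](CC)(CC)CC)Cc1c(OCOC)cc(OC)c(C(=O)[C@H](OCOC)[C@H](O[K])c2ccc(OCOC)cc2OCOC)c1F | intermediate (not isolated)
33 | (2R,3R)-2-[2,4-bis(methoxymethoxy)phenyl]-5-methoxy-3,7-bis(methoxymethoxy)-8-[(2R)-5-methyl-2-(prop-1-en-2-yl)-5-(triethylsilyloxy)hexyl]-2,3-dihydro-4H-chromen-4-one | C=C(C)[C@H](CCC(C)(C)O[Si](CC)(CC)CC)Cc1c(OCOC)cc(OC)c2c1O[C@H](c1ccc(OCOC)cc1OCOC)[C@@H](OCOC)C2=O | intermediate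
34 | (2R,3R)-2-(2,4-dihydroxyphenyl)-3,7-dihydroxy-8-[(2R)-5-hydroxy-5-methyl-2-(prop-1-en-2-yl)hexyl]-5-methoxy-2,3-dihydro-4H-chromen-4-one | C=C(C)[C@H](CCC(C)(C)O)Cc1c(O)cc(OC)c2c1O[C@H](c1ccc(O)cc1O)[C@@H](O)C2=O | target

## Step count and least certain steps

Total: 18 steps. Longest linear sequence: 10 steps (steps 1 to 6, 9, 16, 17 and 18).

**Step 17 (key step).** The most likely failure is retro-aldol cleavage of alkoxide 32, followed by re-addition with loss of the anti relationship, or by simple loss of material. Closure may also be slow because the ketone is twisted out of conjugation by its two ortho substituents, and any excess base could enolise C3. The fallback sets out from 31 and comes back at 33. Compound 31 is silylated with 1-(trimethylsilyl)imidazole to the trimethylsilyl ether of 31, F1. A catalytic amount of anhydrous fluoride (Bu4N[Ph3SiF2] in THF) then removes the silyl group, the alkoxide closes onto C8a, and the fluoride expelled starts the next cycle. No amide base is present and the alkoxide exists only at low concentration, which should suppress both enolisation and bimolecular aldol return.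

**Step 14.** The MOM oxygen offers magnesium a second chelation site, which may erode the anti selectivity or the facial selectivity, and the electron-rich aldehyde may add slowly. The fallback sets out from 22 and 18 and comes back at 31. Ester 22 is converted with MeNH(OMe)·HCl and i-PrMgCl into N-methoxy-N-methyl-2-(methoxymethoxy)acetamide, F2. Aryllithium 29 is acylated with it to give the aryl ketone 1-{2-fluoro-6-methoxy-4-(methoxymethoxy)-3-[(2R)-5-methyl-2-(prop-1-en-2-yl)-5-(triethylsilyloxy)hexyl]phenyl}-2-(methoxymethoxy)ethan-1-one, F3. Enolisation with dicyclohexylboron chloride and Et3N should give the E-enol borinate, whose chair transition state with 20 leads to the anti adducts. This fallback controls only the relative configuration, so 31 would form together with its (2S,3S)-anti isomer, F4, which has to be removed by chromatography on a chiral stationary phase at the cost of half the material.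

**Step 8.** Metalation may occur at the other fluorine-flanked position, between fluorine and methoxy, giving a regioisomeric iodide that is hard to separate. The fallback replaces chelation control by steric control; it sets out from 17 and comes back at 18. Commercial 5-fluorobenzene-1,3-diol, F5, is mono-protected to 3-fluoro-5-(methoxymethoxy)phenol, F6, and silylated to {[3-fluoro-5-(methoxymethoxy)phenyl]oxy}tri(propan-2-yl)silane, F7. The bulky silyloxy group shields both of its neighbours, so the amide base can only remove the proton between fluorine and the MOM ether; iodination gives {[3-fluoro-4-iodo-5-(methoxymethoxy)phenyl]oxy}tri(propan-2-yl)silane, F8. Negishi coupling with 17 gives the silyl analogue of 18, F9. One equivalent of Bu4NF at 0 °C cleaves only the aryl silyl ether to 3-fluoro-5-(methoxymethoxy)-4-[(2R)-5-methyl-2-(prop-1-en-2-yl)-5-(triethylsilyloxy)hexyl]phenol, F10, and methylation with MeI and K2CO3 gives 18. This costs three more steps.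

**Step 16.** The aggregated dilithio species formed from 29 and 30 may react slowly, so that on warming the aryllithium is lost through elimination of lithium fluoride or through proton transfer. The fallback sets out from 28 and comes back at 31. Amide 28 is silylated with 1-(trimethylsilyl)imidazole to its trimethylsilyl ether, F11, a neutral and more soluble electrophile. Addition of 29 then gives the silyl ether F1 already described, and AcOH/THF/H2O at 0 °C frees 31; F1 can equally be taken straight into the fluoride-triggered closure.

**Step 18.** The C3 acetal, deactivated by the ketone, may need acid strong enough to protonate the isopropenyl group, which would lead to addition of methanol or of the C7 phenol, or to ionise the tertiary alcohol. The fallback sets out from 33 and comes back at 34 in two non-protic stages. Me3SiOSO2CF3 with 2,2'-bipyridyl in CH2Cl2 at 0 °C, followed by water, exchanges the four acetals under buffered conditions and gives the triethylsilyl ether of 34, F12. HF·pyridine buffered with pyridine in THF at 0 °C then removes the silyl group.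

## Further compounds

F1 | step 17 | (2R,3R)-3-[2,4-bis(methoxymethoxy)phenyl]-1-{2-fluoro-6-methoxy-4-(methoxymethoxy)-3-[(2R)-5-methyl-2-(prop-1-en-2-yl)-5-(triethylsilyloxy)hexyl]phenyl}-2-(methoxymethoxy)-3-(trimethylsilyloxy)propan-1-one | C=C(C)[C@H](CCC(C)(C)O[Si](CC)(CC)CC)Cc1c(OCOC)cc(OC)c(C(=O)[C@H](OCOC)[C@H](O[Si](C)(C)C)c2ccc(OCOC)cc2OCOC)c1F
F2 | step 14 | N-methoxy-N-methyl-2-(methoxymethoxy)acetamide | COCOCC(=O)N(C)OC
F3 | step 14 | 1-{2-fluoro-6-methoxy-4-(methoxymethoxy)-3-[(2R)-5-methyl-2-(prop-1-en-2-yl)-5-(triethylsilyloxy)hexyl]phenyl}-2-(methoxymethoxy)ethan-1-one | C=C(C)[C@H](CCC(C)(C)O[Si](CC)(CC)CC)Cc1c(OCOC)cc(OC)c(C(=O)COCOC)c1F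
F4 | step 14 | (2S,3S)-3-[2,4-bis(methoxymethoxy)phenyl]-1-{2-fluoro-6-methoxy-4-(methoxymethoxy)-3-[(2R)-5-methyl-2-(prop-1-en-2-yl)-5-(triethylsilyloxy)hexyl]phenyl}-3-hydroxy-2-(methoxymethoxy)propan-1-one | C=C(C)[C@H](CCC(C)(C)O[Si](CC)(CC)CC)Cc1c(OCOC)cc(OC)c(C(=O)[C@@H](OCOC)[C@@H](O)c2ccc(OCOC)cc2OCOC)c1F
F5 | step 8 | 5-fluorobenzene-1,3-diol | Oc1cc(O)cc(F)c1
F6 | step 8 | 3-fluoro-5-(methoxymethoxy)phenol | COCOc1cc(O)cc(F)c1
F7 | step 8 | {[3-fluoro-5-(methoxymethoxy)phenyl]oxy}tri(propan-2-yl)silane | COCOc1cc(O[Si](C(C)C)(C(C)C)C(C)C)cc(F)c1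
F8 | step 8 | {[3-fluoro-4-iodo-5-(methoxymethoxy)phenyl]oxy}tri(propan-2-yl)silane | COCOc1cc(O[Si](C(C)C)(C(C)C)C(C)C)cc(F)c1I
F9 | step 8 | triethyl{[(5R)-6-[2-fluoro-6-(methoxymethoxy)-4-{[tri(propan-2-yl)silyl]oxy}phenyl]-2-methyl-5-(prop-1-en-2-yl)hexan-2-yl]oxy}silane | C=C(C)[C@H](CCC(C)(C)O[Si](CC)(CC)CC)Cc1c(OCOC)cc(O[Si](C(C)C)(C(C)C)C(C)C)cc1F
F10 | step 8 | 3-fluoro-5-(methoxymethoxy)-4-[(2R)-5-methyl-2-(prop-1-en-2-yl)-5-(triethylsilyloxy)hexyl]phenol | C=C(C)[C@H](CCC(C)(C)O[Si](CC)(CC)CC)Cc1c(OCOC)cc(O)cc1F
F11 | step 16 | (2R,3R)-3-[2,4-bis(methoxymethoxy)phenyl]-N-methoxy-2-(methoxymethoxy)-N-methyl-3-(trimethylsilyloxy)propanamide | CON(C)C(=O)[C@H](OCOC)[C@H](O[Si](C)(C)C)c1ccc(OCOC)cc1OCOC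
F12 | step 18 | (2R,3R)-2-(2,4-dihydroxyphenyl)-3,7-dihydroxy-5-methoxy-8-[(2R)-5-methyl-2-(prop-1-en-2-yl)-5-(triethylsilyloxy)hexyl]-2,3-dihydro-4H-chromen-4-one | C=C(C)[C@H](CCC(C)(C)O[Si](CC)(CC)CC)Cc1c(O)cc(OC)c2c1O[C@H](c1ccc(O)cc1O)[C@@H](O)C2=O
A1 | alternative 1 | 5-methoxy-2-[(2R)-5-methyl-2-(prop-1-en-2-yl)-5-(triethylsilyloxy)hexyl]-3-{[tri(propan-2-yl)silyl]oxy}phenol | C=C(C)[C@H](CCC(C)(C)O[Si](CC)(CC)CC)Cc1c(O)cc(OC)cc1O[Si](C(C)C)(C(C)C)C(C)C
A2 | alternative 1 | triethyl{[(5R)-2-methyl-5-(prop-1-en-2-yl)-8-{[tri(propan-2-yl)silyl]oxy}oct-7-yn-2-yl]oxy}silane | C=C(C)[C@H](CCC(C)(C)O[Si](CC)(CC)CC)CC#CO[Si](C(C)C)(C(C)C)C(C)C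
A3 | alternative 1 | 3-methoxycyclobut-2-en-1-one | COC1=CC(=O)C1
A4 | alternative 2 | (2R,3R)-2-[2,4-bis(tert-butyldimethylsilyloxy)phenyl]-7-(tert-butyldimethylsilyloxy)-3-hydroxy-5-methoxy-8-[(2R)-5-methyl-2-(prop-1-en-2-yl)-5-(triethylsilyloxy)hexyl]-2,3-dihydro-4H-chromen-4-one | C=C(C)[C@H](CCC(C)(C)O[Si](CC)(CC)CC)Cc1c(O[Si](C)(C)C(C)(C)C)cc(OC)c2c1O[C@H](c1ccc(O[Si](C)(C)C(C)(C)C)cc1O[Si](C)(C)C(C)(C)C)[C@@H](O)C2=O
A5 | alternative 2 | (2R,3S)-2-[2,4-bis(tert-butyldimethylsilyloxy)phenyl]-6-(tert-butyldimethylsilyloxy)-3-hydroxy-4-methoxy-7-[(2R)-5-methyl-2-(prop-1-en-2-yl)-5-(triethylsilyloxy)hexyl]-2,3-dihydro-1-benzofuran-3-carbaldehyde | C=C(C)[C@H](CCC(C)(C)O[Si](CC)(CC)CC)Cc1c(O[Si](C)(C)C(C)(C)C)cc(OC)c2c1O[C@H](c1ccc(O[Si](C)(C)C(C)(C)C)cc1O[Si](C)(C)C(C)(C)C)[C@]2(O)C=O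
A6 | alternative 3 | (2R,3R)-2-[2,4-bis(methoxymethoxy)phenyl]-3-hydroxy-8-[(2R)-5-hydroxy-5-methyl-2-(prop-1-en-2-yl)hexyl]-5-methoxy-7-(methoxymethoxy)-2,3-dihydro-4H-chromen-4-one | C=C(C)[C@H](CCC(C)(C)O)Cc1c(OCOC)cc(OC)c2c1O[C@H](c1ccc(OCOC)cc1OCOC)[C@@H](O)C2=O
A7 | alternative 3 | 2-[2,4-bis(methoxymethoxy)phenyl]-2-{2-formyl-6-[(2R)-5-hydroxy-5-methyl-2-(prop-1-en-2-yl)hexyl]-3-methoxy-5-(methoxymethoxy)phenoxy}acetaldehyde, both configurations at the aryloxy carbon | C=C(C)[C@H](CCC(C)(C)O)Cc1c(OCOC)cc(OC)c(C=O)c1OC(C=O)c1ccc(OCOC)cc1OCOC
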